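**Assumptions (one line):** The Cu/chiral-diphosphine enantiomer in step 1 delivers the isopropenyl group to the face shown in 4, and the annulation in step 5 gives the C14–OH syn to C9–OH. Atoms are numbered as in the atisane skeleton (C1–C20, C3 = lactone C=O).

## Retrosynthesis
1. Crotobarin comes from a bicyclic keto-lactone 15 by C16 α-methylenation, with the C14 acetate already in place.
2. The bicyclo[2.2.2]octane comes from a SmI2 6-endo ketyl–olefin cyclization of the C15 aldehyde (on C8) onto the exocyclic C12=C16 methylene. This forms the C15–C16 bond and sets C12.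
3. Ring C (a methylenecyclohexane with cis C9/C14 diol) comes from a CrCl2 [3+3] bis-allylation of a quaternary β-ketoaldehyde with 3-bromo-2-(bromomethyl)propene. The δ-lactone comes from the C9 tertiary alcohol and the C3 ester.
4. The β-ketoaldehyde comes from bis-hydroxymethylation of a cyclohexanone at C8, differentiated by axial/equatorial reactivity. The cyclohexanone comes from tandem asymmetric conjugate addition/Michael on 2-methylcyclohexenone, which sets C5 and C10.
5. Ring order: B (step 1), C (step 5), lactone (step 6), bridging bicycle (step 10).

## Route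

**Step 1**
Reactants: 1 (2-methylcyclohex-2-en-1-one), 2 (2-bromopropene, used as isopropenylmagnesium bromide), 3 (methyl acrylate).
Product: 4, methyl 3-[1-methyl-2-oxo-6-(prop-1-en-2-yl)cyclohexyl]propanoate. The chain is trans to the isopropenyl and the methyl is cis to it.
Conditions: isopropenylMgBr (from 2 + Mg), CuBr·SMe2 (10 mol%), chiral ferrocenyl diphosphine (12 mol%), t-BuOMe, –78 °C; then 3, –78 → 0 °C.
Reagents that add atoms: none.
Why: Cu-catalysed asymmetric conjugate addition sets C5. The resulting magnesium enolate then undergoes Michael addition to 3 anti to the new C5 substituent, setting quaternary C10 (tandem 1,4-addition/Michael). Proposed new method: this extends known conjugate addition–enolate trapping to a 2-substituted enone with an acrylate trap.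

**Step 2**
Reactants: 4.
Product: 5, methyl 3-[3,3-bis(hydroxymethyl)-1-methyl-2-oxo-6-(prop-1-en-2-yl)cyclohexyl]propanoate.
Conditions: aq. HCHO (10 equiv), K2CO3 (0.3 equiv), THF/H2O, 0 °C → rt.
Reagents that add atoms: formaldehyde, C=O.
Why: C9 has only one enolizable side (C8), since C10 is quaternary. Double aldol hydroxymethylation therefore gives the gem-bis(hydroxymethyl) quaternary C8. The two CH2OH groups are diastereotopic (one axial, syn-diaxial to C20; one equatorial) and no stereocentre is created.

**Step 3**
Reactants: 5.
Product: 6, the equatorial (C15, anti to C20) CH2OTBS with the axial (C14) CH2OH free.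
Conditions: TBSCl (1.0 equiv), imidazole, CH2Cl2, –20 → 0 °C.
Reagents that add atoms: tert-butyldimethylsilyl chloride, CC(C)(C)[Si](C)(C)Cl.
Why: Silylation occurs at the unhindered equatorial CH2OH, while the axial CH2OH is shielded by the 1,3-diaxial C20 methyl. This makes C8 a stereocentre with C14 up (axial) and C15 down (equatorial).

**Step 4**
Reactants: 6.
Product: 7, the β-ketoaldehyde with C14 as CHO and C15 as CH2OTBS.
Conditions: Dess–Martin periodinane, NaHCO3, CH2Cl2, 0 °C.
Reagents that add atoms: none.
Why: Mild neutral oxidation of the remaining primary alcohol gives the aldehyde. C8 has no α-H, so there is no epimerization, and 7 is used immediately to avoid deformylation.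

**Step 5**
Reactants: 7, 8 (3-bromo-2-(bromomethyl)prop-1-ene).
Product: 9, the cis-fused decalin diol with C9 tertiary OH, C14 secondary OH, exocyclic C12=C16H2 and C15 still as CH2OTBS.
Conditions: CrCl2 (6 equiv), DMF/THF, 25 °C.
Reagents that add atoms: none beyond 8.
Why: Proposed new method: allylchromium from one CH2Br adds chemoselectively to the aldehyde (C13–C14 bond). The second allylchromium, formed from the remaining CH2Br, closes ring C onto the hindered C9 ketone (C9–C11 bond) through a chair-like Zimmerman–Traxler transition state. Closure from the axial C14 tether is necessarily cis, which places C11 up and the C9–O down. Cr(III) chelation of both alkoxides should give the syn 1,3-diol (C14–O down). The closest known reaction is the intramolecular Nozaki–Hiyama–Kishi allylation, extended to a double [3+3] carbocyclization.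

**Step 6**
Reactants: 9.
Product: 10, the δ-lactone (C9–O–C3=O) with C14–OH free.
Conditions: Sc(OTf)3 (5 mol%), toluene, 110 °C, 4 Å MS.
Reagents that add atoms: none (loses MeOH).
Why: Intramolecular Lewis-acid transesterification. The C9–O (down) and the C1 chain (down) are cis on ring B, so the six-membered lactone closes easily. No stereocentre is changed.

**Step 7**
Reactants: 10.
Product: 11, the C14 acetate.
Conditions: Ac2O, Et3N, DMAP, CH2Cl2, rt.
Reagents that add atoms: acetic anhydride, CC(=O)OC(C)=O.
Why: Simple O-acetylation of the secondary alcohol, with retention at C14. This installs the acetate of the target before the radical step.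

**Step 8**
Reactants: 11.
Product: 12, the C15 primary alcohol.
Conditions: HF·pyridine, pyridine/THF, 0 °C → rt.
Reagents that add atoms: none.
Why: Fluoride removes the neopentyl TBS ether while the acetate and lactone survive.

**Step 9**
Reactants: 12.
Product: 13, the C15 aldehyde.
Conditions: Dess–Martin periodinane, NaHCO3, CH2Cl2, rt.
Reagents that add atoms: none.
Why: Oxidation of the primary alcohol to the ketyl precursor.

**Step 10 (key radical step)**
Reactants: 13.
Product: 14, the bicyclo[2.2.2]octane with a C15 secondary alcohol (C15 epimers, irrelevant).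
Conditions: SmI2 (4.5 equiv), HMPA (18 equiv), t-BuOH (2 equiv), THF, 5 mM, –78 → 0 °C.
Reagents that add atoms: none (H from t-BuOH).
Why: Proposed new method: SmI2 converts the aldehyde to a ketyl radical at C15, which attacks the terminal CH2 (C16) of the 1,1-disubstituted C12=C16 alkene in a 6-endo closure. 5-exo attack would need a fully substituted carbon and give a strained bicyclo[2.2.1]. The tertiary bridgehead radical at C12 is reduced by SmI2 and protonated, forming the bicyclo[2.2.2]octane, with C12 fixed by the ring system and C8–C14/C9 stereochemistry untouched. The closest known reaction is SmI2 ketyl–olefin cyclization, applied here as a bridging 6-endo closure.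

**Step 11**
Reactants: 14.
Product: 15, the C15 ketone.
Conditions: Dess–Martin periodinane, NaHCO3, CH2Cl2, rt.
Reagents that add atoms: none.
Why: Oxidation removes the C15 stereocentre and gives the enolizable ketone.

**Step 12**
Reactants: 15.
Product: 16, the Mannich base at C16 (epimeric).
Conditions: LiHMDS (1.05 equiv), THF, –78 °C; then Eschenmoser's salt, –78 → 0 °C.
Reagents that add atoms: dimethyl(methylene)ammonium iodide, C[N+](C)=C.[I-].
Why: Kinetic enolization occurs selectively at the ketone, and only C16 is enolizable, since C8 is quaternary. Mannich aminomethylation then gives the C17 precursor.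

**Step 13**
Reactants: 16.
Product: 17, crotobarin.
Conditions: MeI, CH2Cl2, rt; then DBU, rt.
Reagents that add atoms: none (the NMe3 group is lost).
Why: Quaternization followed by E1cB/Hofmann-type elimination gives the exocyclic α-methylene ketone C16=C17 without touching the acetate or lactone.

## Compound list
1 | 2-methylcyclohex-2-en-1-one | CC1=CCCCC1=O | starting material
2 | 2-bromopropene (as isopropenylMgBr) | C=C(C)Br | starting material
3 | methyl acrylate | C=CC(=O)OC | starting material
4 | keto ester (C5, C10 set) | O=C1CCC[C@@H](C(C)=C)[C@]1(C)CCC(=O)OC | intermediate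
5 | gem-bis(hydroxymethyl) ketone | O=C1C(CO)(CO)CC[C@@H](C(C)=C)[C@]1(C)CCC(=O)OC | intermediate
6 | mono-TBS ether (C15-OTBS, C14-OH free) | O=C1[C@](CO)(CO[Si](C)(C)C(C)(C)C)CC[C@@H](C(C)=C)[C@]1(C)CCC(=O)OC | intermediate
7 | β-ketoaldehyde | O=C1[C@](C=O)(CO[Si](C)(C)C(C)(C)C)CC[C@@H](C(C)=C)[C@]1(C)CCC(=O)OC | intermediate
8 | 3-bromo-2-(bromomethyl)prop-1-ene | C=C(CBr)CBr | starting material
9 | ring C diol (methylene, C9-OH, C14-OH) | C=C1C[C@H](O)[C@@]2(CO[Si](C)(C)C(C)(C)C)CC[C@@H](C(C)=C)[C@](C)(CCC(=O)OC)[C@@]2(O)C1 | intermediate
10 | δ-lactone | C=C1C[C@H](O)[C@@]2(CO[Si](C)(C)C(C)(C)C)CC[C@@H](C(C)=C)[C@]3(C)CCC(=O)O[C@]23C1 | intermediate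
11 | C14 acetate | C=C1C[C@H](OC(C)=O)[C@@]2(CO[Si](C)(C)C(C)(C)C)CC[C@@H](C(C)=C)[C@]3(C)CCC(=O)O[C@]23C1 | intermediate
12 | C15 primary alcohol | C=C1C[C@H](OC(C)=O)[C@@]2(CO)CC[C@@H](C(C)=C)[C@]3(C)CCC(=O)O[C@]23C1 | intermediate
13 | C15 aldehyde | C=C1C[C@H](OC(C)=O)[C@@]2(C=O)CC[C@@H](C(C)=C)[C@]3(C)CCC(=O)O[C@]23C1 | intermediate
14 | bicyclic alcohol (C15 epimeric) | C1C(O)[C@]23CC[C@@H](C(=C)C)[C@]4(C)CCC(=O)O[C@@]42C[C@H]1C[C@@H]3OC(C)=O | intermediate
15 | bicyclic ketone | C1C(=O)[C@]23CC[C@@H](C(=C)C)[C@]4(C)CCC(=O)O[C@@]42C[C@H]1C[C@@H]3OC(C)=O | intermediate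
16 | Mannich base (C16 epimeric) | CN(C)CC1C(=O)[C@]23CC[C@@H](C(=C)C)[C@]4(C)CCC(=O)O[C@@]42C[C@H]1C[C@@H]3OC(C)=O | intermediate
17 | crotobarin | C=C1C(=O)[C@]23CC[C@@H](C(=C)C)[C@]4(C)CCC(=O)O[C@@]42C[C@H]1C[C@@H]3OC(C)=O | target

**Total steps:** 13. **Longest linear sequence:** 13, from 1.

**Three steps most likely to fail**
1. **Step 10 (SmI2 6-endo bridging).** The aldehyde may simply be reduced to the alcohol, or pinacol-couple.
   - *Fallback (changes approach):* Switch to acyl-radical polarity. Generate the acyl radical from 13 by decatungstate/HAT photocatalysis, or use Rh-catalysed alkene hydroacylation. Either closes the same C15–C16 bond and gives ketone 15 directly, skipping steps 10–11.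
2. **Step 5 (double Cr allylation onto the C9 ketone flanked by two quaternary carbons).** It may stop after mono-allylation, close with the wrong C9 or C14 configuration, or form a 3-methylenetetrahydrofuran by alkoxide displacement of the allylic bromide.
   - *Fallback (changes approach):* Do it stepwise. Allylate the aldehyde with 8/Zn, protect C14–OH as its TBS ether, then close ring C by intramolecular SmI2 or NHK allylation of the ketone. If C14 comes out epimeric, oxidize and reduce stereoselectively after step 7.
3. **Step 1 (tandem asymmetric conjugate addition/Michael).** Low ee or dr is likely, and a Michael–aldol side reaction of the ester enolate is possible.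
   - *Fallback (changes approach):* Run the conjugate addition racemically (or with modest ee) and Michael-trap in two stages. Then resolve the derived keto-acid classically with (S)-1-phenylethylamine, and re-esterify.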